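**Plan**

- Retrosynthetic cuts: C11=C12 last (ring A C15 dienal + ring B C25 ylide), then C11'=C12' (C10 dialdehyde + ring B C15 ylide), then the ring–alkyne bonds C6–C7 and C6'–C7' (two ring triflates + one (E)-enynol), and finally C3–O and C6–O of ring A back to O2.
- Forward, ring A: enone → ring dienyl triflate → Sonogashira coupling → acetate → O2 bridges C3 and C6 (the only ring closed, reopened in the next step) → cis-diol → resolution → (7E)-triol → dienal.
- Forward, ring B and chain: ketoisophorone → trans-hydroxy ketone → enol triflate → Sonogashira coupling → C15 tributylphosphonium salt → C25 aldehyde → C25 phosphonium salt → Wittig union with the ring A dienal.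
- Enabling feature: in ring A the hydroxyls at C3 and C6 are cis and flank the C4=C5 alkene; this is the pattern left when a peroxide bridge across C3/C6 of a C3=C4–C5=C6 ring diene is reduced.
- Stereochemistry: cis-C3/C6 from the suprafacial cycloaddition; their absolute configuration from lipase resolution; C3' from yeast reduction followed by substrate-controlled hydrogenation; 9E/9'E from the enynol, 7E from alkoxide-directed hydroalumination, 11E/11'E from the Wittig steps.

Key step: step 4

Numbering: carotenoid numbering throughout; ring A is the 3,6-diol ring (C1–C6, chain from C6), ring B the acetylenic ring (primed locants). Polyenes are handled under argon in the dark.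

Assumption: in step 6 the lipase is taken to acylate the (3S) carbinol, the enantiomer that places the bulkier CH2–CMe2 flank of C3 in the large pocket; if the enzyme prefers the mirror image, the unreacted alcohol is carried on instead, because step 7 removes every ester alike.

**Step 1**
Reactants: 1 2,6,6-trimethylcyclohex-2-en-1-one
Product: 3 2,6,6-trimethylcyclohexa-1,3-dien-1-yl trifluoromethanesulfonate, via lithium dienolate 2 (not isolated)
Conditions: LiN(i-Pr)2 (LDA), THF, −78 °C; then PhNTf2, −78 °C to 0 °C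
Reagents that add atoms: N-phenylbis(trifluoromethanesulfonimide), O=S(=O)(N(c1ccccc1)S(=O)(=O)C(F)(F)F)C(F)(F)F
Why: With no α' hydrogen available, the amide base should remove a γ-hydrogen from the ring CH2 next to the alkene to give the through-conjugated dienolate, and O-sulfonylation (enol triflate formation) then fixes the C3=C4–C5=C6 diene.

**Step 2**
Reactants: 3 2,6,6-trimethylcyclohexa-1,3-dien-1-yl trifluoromethanesulfonate; 4 (E)-3-methylpent-2-en-4-yn-1-ol
Product: 5 (E)-3-methyl-5-(2,6,6-trimethylcyclohexa-1,3-dien-1-yl)pent-2-en-4-yn-1-ol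
Conditions: Pd(PPh3)4 (cat.), CuI (cat.), i-Pr2NH, THF, rt, argon
Reagents that add atoms: none
Why: Sonogashira coupling of an alkenyl triflate with a terminal alkyne forms C6–C7 under mild amine conditions that leave the free hydroxyl and the (9E) alkene of 4 unchanged.

**Step 3**
Reactants: 5 (E)-3-methyl-5-(2,6,6-trimethylcyclohexa-1,3-dien-1-yl)pent-2-en-4-yn-1-ol
Product: 6 (E)-3-methyl-5-(2,6,6-trimethylcyclohexa-1,3-dien-1-yl)pent-2-en-4-yn-1-yl acetate
Conditions: Ac2O, pyridine, DMAP (cat.), CH2Cl2, 0 °C to rt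
Reagents that add atoms: acetic anhydride, CC(=O)OC(C)=O
Why: DMAP-catalysed acylation of the primary allylic alcohol is routine, and the ester lowers the electron density of C9=C10 and later lets the lipase act on C3 alone.

**Step 4**
Reactants: 6 (E)-3-methyl-5-(2,6,6-trimethylcyclohexa-1,3-dien-1-yl)pent-2-en-4-yn-1-yl acetate
Product: 7 rac-(E)-3-methyl-5-[(1R,4S)-6,7,7-trimethyl-2,3-dioxabicyclo[2.2.2]oct-5-en-1-yl]pent-2-en-4-yn-1-yl acetate (racemate; the enantiomer later carried on is the one named)
Conditions: O2, 5,10,15,20-tetraphenylporphyrin (cat.), white LED light, CH2Cl2, −20 °C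
Reagents that add atoms: dioxygen, O=O
Why: Light and the porphyrin sensitiser convert O2 into its singlet state, which adds as the 2π partner to the s-cis C3=C4–C5=C6 diene of ring A in a concerted suprafacial [4+2] cycloaddition, forming C3–O and C6–O together and moving the alkene to C4=C5. The closest known reaction type is the dye-sensitised photooxygenation of cyclohexa-1,3-dienes to 2,3-dioxabicyclo[2.2.2]oct-5-enes (α-terpinene to ascaridole). The one new ring, the six-membered 1,2-dioxene O–C3–C4=C5–C6–O, closes by this cycloaddition across the 1,4-positions of the carbocycle and therefore arises as a peroxide bridge. The relative configuration of C3 and C6 is set by the suprafacial mode, both oxygens necessarily sitting on one ring face, whereas the two diene faces are enantiotopic, so the bridge forms as a racemate whose absolute configuration is settled in step 6. The step needs cycloaddition at the ring diene in preference to ene hydroperoxidation or attack on the side chain; the ring-locked s-cis geometry and high electron density of the trialkyl-substituted diene should let cycloaddition outrun hydrogen abstraction from the C5 methyl or C2, C9=C10 is deactivated by conjugation with the alkyne and by the allylic acetoxy group, and the low temperature further disfavours ene pathways.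

**Step 5**
Reactants: 7 rac-(E)-3-methyl-5-[(1R,4S)-6,7,7-trimethyl-2,3-dioxabicyclo[2.2.2]oct-5-en-1-yl]pent-2-en-4-yn-1-yl acetate
Product: 8 rac-(E)-5-[(1R,4S)-1,4-dihydroxy-2,6,6-trimethylcyclohex-2-en-1-yl]-3-methylpent-2-en-4-yn-1-yl acetate (cis-diol)
Conditions: thiourea, MeOH, 0 °C to rt
Reagents that add atoms: none
Why: Thiourea reduction of a bicyclic endoperoxide cleaves only the O–O bond (sulfur attacks oxygen, then solvolysis), so both C–O bonds stay on the face where they were formed and the cis-3,6-diol should result without any base that could trigger a Kornblum–DeLaMare rearrangement at C3–H.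

**Step 6**
Reactants: 8 rac-(E)-5-[(1R,4S)-1,4-dihydroxy-2,6,6-trimethylcyclohex-2-en-1-yl]-3-methylpent-2-en-4-yn-1-yl acetate
Product: 9 (E)-5-[(1R,4S)-4-acetoxy-1-hydroxy-2,6,6-trimethylcyclohex-2-en-1-yl]-3-methylpent-2-en-4-yn-1-yl acetate
Conditions: immobilised Burkholderia cepacia lipase, vinyl acetate, t-BuOMe, 30 °C, stopped near half conversion
Reagents that add atoms: vinyl acetate, C=COC(C)=O
Why: Lipase-catalysed kinetic resolution by irreversible transesterification should acylate only the secondary C3 carbinol of one enantiomer (the tertiary C6 hydroxyl is inert), here taken to be the (3S) alcohol, so that diacetate 9 with the C3/C6 configuration of the target is separated by chromatography from the unreacted mirror-image diol.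

**Step 7**
Reactants: 9 (E)-5-[(1R,4S)-4-acetoxy-1-hydroxy-2,6,6-trimethylcyclohex-2-en-1-yl]-3-methylpent-2-en-4-yn-1-yl acetate
Product: 11 (2E,4E)-5-[(1R,4S)-1,4-dihydroxy-2,6,6-trimethylcyclohex-2-en-1-yl]-3-methylpenta-2,4-dien-1-ol, via alkynyl triol aluminate 10 (not isolated)
Conditions: LiAlH4 (excess), THF, 0 °C to rt; aqueous potassium sodium tartrate work-up
Reagents that add atoms: none
Why: The hydride first cleaves both acetates, after which the C6 alkoxide delivers hydride across C7≡C8 in the anti hydroalumination typical of propargylic alcohols, so protonolysis should give only the (7E)-alkene while C3, C6 and the (9E) bond stay unchanged.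

**Step 8**
Reactants: 11 (2E,4E)-5-[(1R,4S)-1,4-dihydroxy-2,6,6-trimethylcyclohex-2-en-1-yl]-3-methylpenta-2,4-dien-1-ol
Product: 12 (2E,4E)-5-[(1R,4S)-1,4-dihydroxy-2,6,6-trimethylcyclohex-2-en-1-yl]-3-methylpenta-2,4-dienal
Conditions: [Cu(MeCN)4]OTf (cat.), 2,2'-bipyridine (cat.), TEMPO (cat.), N-methylimidazole (cat.), air, MeCN, rt
Reagents that add atoms: none
Why: Copper/TEMPO aerobic oxidation is selective for primary alcohols (here a dienylic one) over the secondary allylic C3 carbinol and the tertiary C6 carbinol, and its near-neutral conditions should spare the acid-labile doubly allylic C6 hydroxyl and the 2E geometry.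

**Step 9**
Reactants: 13 2,6,6-trimethylcyclohex-2-ene-1,4-dione (ketoisophorone)
Product: 14 (6R)-2,2,6-trimethylcyclohexane-1,4-dione
Conditions: fermenting baker's yeast (Saccharomyces cerevisiae), sucrose, water, 30 °C
Reagents that add atoms: none
Why: The ene-reductase activity of the yeast adds hydrogen across the C=C bond of the ene-dione on one enantioface, which sets the methyl-bearing centre as (6R) under enzyme control.

**Step 10**
Reactants: 14 (6R)-2,2,6-trimethylcyclohexane-1,4-dione
Product: 15 (4R,6R)-4-hydroxy-2,2,6-trimethylcyclohexan-1-one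
Conditions: H2, Raney Ni (washed neutral), MeOH, rt
Reagents that add atoms: none
Why: Heterogeneous hydrogenation should reduce only the unhindered C4 ketone (C1 lies between a quaternary and a tertiary carbon) and add hydrogen from the side remote from the axial C2 methyl, so the trans (4R) alcohol should predominate by substrate control and the minor cis epimer is removed by crystallisation.

**Step 11**
Reactants: 15 (4R,6R)-4-hydroxy-2,2,6-trimethylcyclohexan-1-one
Product: 16 (4R,6R)-4-[(tert-butyldimethylsilyl)oxy]-2,2,6-trimethylcyclohexan-1-one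
Conditions: TBSCl, imidazole, DMF, rt
Reagents that add atoms: tert-butyldimethylsilyl chloride, CC(C)(C)[Si](C)(C)Cl
Why: Imidazole-promoted silylation masks the secondary hydroxyl, which would otherwise consume base and triflating agent in the next step.

**Step 12**
Reactants: 16 (4R,6R)-4-[(tert-butyldimethylsilyl)oxy]-2,2,6-trimethylcyclohexan-1-one
Product: 18 (4R)-4-[(tert-butyldimethylsilyl)oxy]-2,6,6-trimethylcyclohex-1-en-1-yl trifluoromethanesulfonate, via lithium enolate 17 (not isolated)
Conditions: LiN(i-Pr)2 (LDA), THF, −78 °C to 0 °C; then PhNTf2, 0 °C to rt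
Reagents that add atoms: N-phenylbis(trifluoromethanesulfonimide), O=S(=O)(N(c1ccccc1)S(=O)(=O)C(F)(F)F)C(F)(F)F
Why: The ketone has a single α-hydrogen, so deprotonation gives the tetrasubstituted enolate and O-sulfonylation the enol triflate; the methyl-bearing stereocentre, having controlled step 10, is erased on purpose while the silyloxy-bearing carbon is untouched.

**Step 13**
Reactants: 18 (4R)-4-[(tert-butyldimethylsilyl)oxy]-2,6,6-trimethylcyclohex-1-en-1-yl trifluoromethanesulfonate; 4 (E)-3-methylpent-2-en-4-yn-1-ol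
Product: 19 (E)-5-[(4R)-4-[(tert-butyldimethylsilyl)oxy]-2,6,6-trimethylcyclohex-1-en-1-yl]-3-methylpent-2-en-4-yn-1-ol
Conditions: Pd(PPh3)4 (cat.), CuI (cat.), i-Pr2NH, DMF, 50 °C, argon
Reagents that add atoms: none
Why: A second Sonogashira coupling forms C6'–C7'; hindered 2,6,6-trimethylcyclohexenyl triflates are established partners for terminal enynes at slightly raised temperature, and the (9'E) geometry comes unchanged from 4.

**Step 14**
Reactants: 19 (E)-5-[(4R)-4-[(tert-butyldimethylsilyl)oxy]-2,6,6-trimethylcyclohex-1-en-1-yl]-3-methylpent-2-en-4-yn-1-ol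
Product: 20 (E)-5-[(4R)-4-hydroxy-2,6,6-trimethylcyclohex-1-en-1-yl]-3-methylpent-2-en-4-yn-1-ol
Conditions: TBAF, THF, rt
Reagents that add atoms: none
Why: Fluoride desilylation frees the 3'-hydroxyl, a spectator in all later steps, so the final coupling can deliver the target without a late deprotection.

**Step 15**
Reactants: 20 (E)-5-[(4R)-4-hydroxy-2,6,6-trimethylcyclohex-1-en-1-yl]-3-methylpent-2-en-4-yn-1-ol
Product: 21 (E)-5-[(4R)-4-hydroxy-2,6,6-trimethylcyclohex-1-en-1-yl]-3-methylpent-2-en-4-yn-1-yl bromide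
Conditions: CBr4 (1.1 equiv), PPh3 (1.1 equiv), CH2Cl2, −20 °C to 0 °C
Reagents that add atoms: carbon tetrabromide, BrC(Br)(Br)Br
Why: In this Appel reaction the unhindered primary allylic hydroxyl forms its alkoxyphosphonium ion and is displaced by bromide (SN2, E geometry kept) much faster than the hindered, non-allylic ring carbinol.

**Step 16**
Reactants: 21 (E)-5-[(4R)-4-hydroxy-2,6,6-trimethylcyclohex-1-en-1-yl]-3-methylpent-2-en-4-yn-1-yl bromide
Product: 22 tributyl{(E)-5-[(4R)-4-hydroxy-2,6,6-trimethylcyclohex-1-en-1-yl]-3-methylpent-2-en-4-yn-1-yl}phosphonium bromide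
Conditions: PBu3, EtOAc, rt
Reagents that add atoms: tributylphosphine, CCCCP(CCCC)CCCC
Why: SN2 alkylation of the strongly nucleophilic trialkylphosphine by the primary allylic bromide should give the phosphonium salt at room temperature without touching the (9'E) alkene.

**Step 17**
Reactants: 22 tributyl{(E)-5-[(4R)-4-hydroxy-2,6,6-trimethylcyclohex-1-en-1-yl]-3-methylpent-2-en-4-yn-1-yl}phosphonium bromide; 23 (2E,4E,6E)-2,7-dimethylocta-2,4,6-trienedial
Product: 25 (2E,4E,6E,8E,10E)-13-[(4R)-4-hydroxy-2,6,6-trimethylcyclohex-1-en-1-yl]-2,7,11-trimethyltrideca-2,4,6,8,10-pentaen-12-ynal, via tributylphosphonium ylide 24 (not isolated)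
Conditions: NaOMe, CH2Cl2/MeOH, 0 °C to rt; 23 in excess (about 2 equiv), 22 added slowly
Reagents that add atoms: none
Why: This Wittig olefination forms C11'=C12'; the reactive, short-lived allylic tributylphosphonium ylide is expected to be E-selective and to be trapped before rotation about C9'–C10' can erode the (9'E) geometry, and the excess of the C10 dialdehyde, which is more electrophilic than its mono-adduct, should hold the reaction at mono-olefination.

**Step 18**
Reactants: 25 (2E,4E,6E,8E,10E)-13-[(4R)-4-hydroxy-2,6,6-trimethylcyclohex-1-en-1-yl]-2,7,11-trimethyltrideca-2,4,6,8,10-pentaen-12-ynal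
Product: 26 (2E,4E,6E,8E,10E)-13-[(4R)-4-hydroxy-2,6,6-trimethylcyclohex-1-en-1-yl]-2,7,11-trimethyltrideca-2,4,6,8,10-pentaen-12-yn-1-ol
Conditions: NaBH4, MeOH/THF, 0 °C
Reagents that add atoms: none
Why: Borohydride reduces the conjugated aldehyde chemoselectively in the 1,2-sense, the alkyne and the polyene being inert.

**Step 19**
Reactants: 26 (2E,4E,6E,8E,10E)-13-[(4R)-4-hydroxy-2,6,6-trimethylcyclohex-1-en-1-yl]-2,7,11-trimethyltrideca-2,4,6,8,10-pentaen-12-yn-1-ol
Product: 27 {(2E,4E,6E,8E,10E)-13-[(4R)-4-hydroxy-2,6,6-trimethylcyclohex-1-en-1-yl]-2,7,11-trimethyltrideca-2,4,6,8,10-pentaen-12-yn-1-yl}triphenylphosphonium bromide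
Conditions: PPh3·HBr, CH2Cl2, 0 °C to rt
Reagents that add atoms: triphenylphosphine hydrobromide, [Br-].c1ccc(cc1)[PH+](c1ccccc1)c1ccccc1
Why: In this classical salt formation of polyene chemistry, protonation and ionisation of the allylic alcohol give a delocalised polyenyl cation that the phosphine captures at the chain terminus, so the conjugated primary phosphonium salt should form while the non-allylic 3'-hydroxyl stays untouched.

**Step 20**
Reactants: 27 {(2E,4E,6E,8E,10E)-13-[(4R)-4-hydroxy-2,6,6-trimethylcyclohex-1-en-1-yl]-2,7,11-trimethyltrideca-2,4,6,8,10-pentaen-12-yn-1-yl}triphenylphosphonium bromide; 12 (2E,4E)-5-[(1R,4S)-1,4-dihydroxy-2,6,6-trimethylcyclohex-2-en-1-yl]-3-methylpenta-2,4-dienal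
Product: 29 all-E target triol with (3S,6R)-3,6-dihydroxy ring A and (3'R)-3'-hydroxy-7',8'-didehydro ring B, via triphenylphosphonium ylide 28 (not isolated)
Conditions: NaOMe (excess), CH2Cl2/MeOH, 0 °C to rt, argon, dark; chromatography and crystallisation in the dark
Reagents that add atoms: none
Why: This Wittig olefination forms C11=C12 and joins the two halves; methoxide deprotonates only the phosphonium salt, the three free hydroxyls are spectators, the new disubstituted alkene should be mainly E, and any hindered (11Z) isomer is expected to revert on gentle warming kept short enough to spare the (9'E) bond.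

**Compound list**

1 | 2,6,6-trimethylcyclohex-2-en-1-one | CC1=CCCC(C)(C)C1=O | starting material
2 | lithium 2,6,6-trimethylcyclohexa-1,3-dien-1-olate | [Li+].[O-]C1=C(C)C=CCC1(C)C | intermediate (not isolated)
3 | 2,6,6-trimethylcyclohexa-1,3-dien-1-yl trifluoromethanesulfonate | CC1=C(OS(=O)(=O)C(F)(F)F)C(C)(C)CC=C1 | intermediate
4 | (E)-3-methylpent-2-en-4-yn-1-ol | C#C/C(C)=C/CO | starting material
5 | (E)-3-methyl-5-(2,6,6-trimethylcyclohexa-1,3-dien-1-yl)pent-2-en-4-yn-1-ol | CC1=C(C#C/C(C)=C/CO)C(C)(C)CC=C1 | intermediate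
6 | (E)-3-methyl-5-(2,6,6-trimethylcyclohexa-1,3-dien-1-yl)pent-2-en-4-yn-1-yl acetate | CC1=C(C#C/C(C)=C/COC(C)=O)C(C)(C)CC=C1 | intermediate
7 | rac-(E)-3-methyl-5-[(1R,4S)-6,7,7-trimethyl-2,3-dioxabicyclo[2.2.2]oct-5-en-1-yl]pent-2-en-4-yn-1-yl acetate (racemate, one enantiomer drawn) | CC1=C[C@@H](O2)CC(C)(C)[C@]1(O2)C#C/C(C)=C/COC(C)=O | intermediate
8 | rac-(E)-5-[(1R,4S)-1,4-dihydroxy-2,6,6-trimethylcyclohex-2-en-1-yl]-3-methylpent-2-en-4-yn-1-yl acetate (racemate, one enantiomer drawn) | CC1=C[C@@H](O)CC(C)(C)[C@]1(O)C#C/C(C)=C/COC(C)=O | intermediate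
9 | (E)-5-[(1R,4S)-4-acetoxy-1-hydroxy-2,6,6-trimethylcyclohex-2-en-1-yl]-3-methylpent-2-en-4-yn-1-yl acetate | CC1=C[C@@H](OC(C)=O)CC(C)(C)[C@]1(O)C#C/C(C)=C/COC(C)=O | intermediate
10 | (E)-5-[(1R,4S)-1,4-dihydroxy-2,6,6-trimethylcyclohex-2-en-1-yl]-3-methylpent-2-en-4-yn-1-ol, present as its alkoxyaluminate | CC1=C[C@@H](O)CC(C)(C)[C@]1(O)C#C/C(C)=C/CO | intermediate (not isolated)
11 | (2E,4E)-5-[(1R,4S)-1,4-dihydroxy-2,6,6-trimethylcyclohex-2-en-1-yl]-3-methylpenta-2,4-dien-1-ol | CC1=C[C@@H](O)CC(C)(C)[C@]1(O)/C=C/C(C)=C/CO | intermediate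
12 | (2E,4E)-5-[(1R,4S)-1,4-dihydroxy-2,6,6-trimethylcyclohex-2-en-1-yl]-3-methylpenta-2,4-dienal | CC1=C[C@@H](O)CC(C)(C)[C@]1(O)/C=C/C(C)=C/C=O | intermediate
13 | 2,6,6-trimethylcyclohex-2-ene-1,4-dione (ketoisophorone) | CC1=CC(=O)CC(C)(C)C1=O | starting material
14 | (6R)-2,2,6-trimethylcyclohexane-1,4-dione | O=C1[C@H](C)CC(=O)CC1(C)C | intermediate
15 | (4R,6R)-4-hydroxy-2,2,6-trimethylcyclohexan-1-one | O=C1[C@H](C)C[C@@H](O)CC1(C)C | intermediate
16 | (4R,6R)-4-[(tert-butyldimethylsilyl)oxy]-2,2,6-trimethylcyclohexan-1-one | O=C1[C@H](C)C[C@@H](O[Si](C)(C)C(C)(C)C)CC1(C)C | intermediate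
17 | lithium (4R)-4-[(tert-butyldimethylsilyl)oxy]-2,6,6-trimethylcyclohex-1-en-1-olate | [Li+].[O-]C1=C(C)C[C@@H](O[Si](C)(C)C(C)(C)C)CC1(C)C | intermediate (not isolated)
18 | (4R)-4-[(tert-butyldimethylsilyl)oxy]-2,6,6-trimethylcyclohex-1-en-1-yl trifluoromethanesulfonate | O=S(=O)(OC1=C(C)C[C@@H](O[Si](C)(C)C(C)(C)C)CC1(C)C)C(F)(F)F | intermediate
19 | (E)-5-[(4R)-4-[(tert-butyldimethylsilyl)oxy]-2,6,6-trimethylcyclohex-1-en-1-yl]-3-methylpent-2-en-4-yn-1-ol | OC/C=C(\C)C#CC1=C(C)C[C@@H](O[Si](C)(C)C(C)(C)C)CC1(C)C | intermediate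
20 | (E)-5-[(4R)-4-hydroxy-2,6,6-trimethylcyclohex-1-en-1-yl]-3-methylpent-2-en-4-yn-1-ol | OC/C=C(\C)C#CC1=C(C)C[C@@H](O)CC1(C)C | intermediate
21 | (E)-5-[(4R)-4-hydroxy-2,6,6-trimethylcyclohex-1-en-1-yl]-3-methylpent-2-en-4-yn-1-yl bromide | BrC/C=C(\C)C#CC1=C(C)C[C@@H](O)CC1(C)C | intermediate
22 | tributyl{(E)-5-[(4R)-4-hydroxy-2,6,6-trimethylcyclohex-1-en-1-yl]-3-methylpent-2-en-4-yn-1-yl}phosphonium bromide | [Br-].CCCC[P+](CCCC)(CCCC)C/C=C(\C)C#CC1=C(C)C[C@@H](O)CC1(C)C | intermediate
23 | (2E,4E,6E)-2,7-dimethylocta-2,4,6-trienedial | O=C/C(C)=C/C=C/C=C(\C)C=O | starting material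
24 | ylide of 22 (tributylphosphonium allylide) | CCCC[P+](CCCC)(CCCC)[CH-]/C=C(\C)C#CC1=C(C)C[C@@H](O)CC1(C)C | intermediate (not isolated)
25 | (2E,4E,6E,8E,10E)-13-[(4R)-4-hydroxy-2,6,6-trimethylcyclohex-1-en-1-yl]-2,7,11-trimethyltrideca-2,4,6,8,10-pentaen-12-ynal | O=C/C(C)=C/C=C/C=C(C)/C=C/C=C(\C)C#CC1=C(C)C[C@@H](O)CC1(C)C | intermediate
26 | (2E,4E,6E,8E,10E)-13-[(4R)-4-hydroxy-2,6,6-trimethylcyclohex-1-en-1-yl]-2,7,11-trimethyltrideca-2,4,6,8,10-pentaen-12-yn-1-ol | OC/C(C)=C/C=C/C=C(C)/C=C/C=C(\C)C#CC1=C(C)C[C@@H](O)CC1(C)C | intermediate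
27 | {(2E,4E,6E,8E,10E)-13-[(4R)-4-hydroxy-2,6,6-trimethylcyclohex-1-en-1-yl]-2,7,11-trimethyltrideca-2,4,6,8,10-pentaen-12-yn-1-yl}triphenylphosphonium bromide | [Br-].c1ccccc1[P+](c1ccccc1)(c1ccccc1)C/C(C)=C/C=C/C=C(C)/C=C/C=C(\C)C#CC1=C(C)C[C@@H](O)CC1(C)C | intermediate
28 | ylide of 27 (triphenylphosphonium polyenylide) | c1ccccc1[P+](c1ccccc1)(c1ccccc1)[CH-]/C(C)=C/C=C/C=C(C)/C=C/C=C(\C)C#CC1=C(C)C[C@@H](O)CC1(C)C | intermediate (not isolated)
29 | all-E C40 triol: (3S,6R)-3,6-dihydroxy-4,5-ene ring A, 7E to 11'E polyene, 7',8'-alkyne, (3'R)-3'-hydroxy ring B | CC1=C[C@@H](O)CC(C)(C)[C@]1(O)/C=C/C(C)=C/C=C/C(C)=C/C=C/C=C(C)/C=C/C=C(\C)C#CC1=C(C)C[C@@H](O)CC1(C)C | target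

**Step count and risks**

Total: 20 steps. Longest linear sequence: 12 steps (13 to 29, steps 9–20); the ring A branch (steps 1–8) joins in step 20.

Steps most likely to fail:

1. Step 4. Ene-type hydroperoxidation (hydrogen abstraction from the C5 methyl or from C2) or oxidation of the enyne chain may compete with cycloaddition, and the bridged peroxide may rearrange homolytically on isolation. The fallback sets out from 13 and comes back at 11. Asymmetric transfer hydrogenation of the unhindered C4 carbonyl of 13 with RuCl(p-cymene)(TsDPEN) in i-PrOH, using the catalyst antipode that gives the 4S alcohol, would give (4S)-4-hydroxy-2,6,6-trimethylcyclohex-2-en-1-one F1. TBSCl and imidazole would convert it into (4S)-4-[(tert-butyldimethylsilyl)oxy]-2,6,6-trimethylcyclohex-2-en-1-one F2. 1,2-Addition of the dilithium derivative of 4 (n-BuLi, THF, −78 °C) to the remaining hindered ketone would give, after chromatographic removal of the C6 epimer, (E)-5-[(1R,4S)-4-[(tert-butyldimethylsilyl)oxy]-1-hydroxy-2,6,6-trimethylcyclohex-2-en-1-yl]-3-methylpent-2-en-4-yn-1-ol F3. LiAlH4 would reduce C7≡C8 to give (2E,4E)-5-[(1R,4S)-4-[(tert-butyldimethylsilyl)oxy]-1-hydroxy-2,6,6-trimethylcyclohex-2-en-1-yl]-3-methylpenta-2,4-dien-1-ol F4, and TBAF would release 11. This path gives up the built-in cis control of the peroxide bridge but needs no resolution.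

2. Step 6. The enzyme may discriminate poorly between the enantiomers at the hindered ring carbinol, acylate very slowly, or prefer the mirror-image alcohol. The fallback sets out from 8 and comes back at 11. Esterification of racemic 8 at C3 with (S)-O-methylmandelic acid (DCC, DMAP, CH2Cl2) would give two diastereomeric esters separable on silica. The diastereomer with the (3S,6R) ring, (E)-5-[(1R,4S)-1-hydroxy-4-{[(2S)-2-methoxy-2-phenylacetyl]oxy}-2,6,6-trimethylcyclohex-2-en-1-yl]-3-methylpent-2-en-4-yn-1-yl acetate F5, would be subjected to the LiAlH4 conditions of step 7, which cleave both esters and reduce the alkyne, giving 11.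

3. Step 17. Rotation within the allylic ylide may erode the (9'E) geometry, E selectivity at C11'=C12' may be incomplete, and the dialdehyde may be olefinated twice. The fallback sets out from 20 and 23 and comes back at 27; the roles are reversed so that no ylide is ever formed next to C9'=C10'. MnO2 in CH2Cl2 would oxidise only the primary allylic hydroxyl of 20 to (E)-5-[(4R)-4-hydroxy-2,6,6-trimethylcyclohex-1-en-1-yl]-3-methylpent-2-en-4-ynal F6. NaBH4 would reduce 23 to (2E,4E,6E)-2,7-dimethylocta-2,4,6-triene-1,8-diol F7, and PPh3·HBr would convert this into [(2E,4E,6E)-2,7-dimethylocta-2,4,6-triene-1,8-diyl]bis(triphenylphosphonium) dibromide F8. Treating an excess of F8 with one equivalent of NaOMe and F6 would give, by a single Wittig reaction, the C25 salt 27 directly.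

**Further compounds**

F1 | step 4 | (4S)-4-hydroxy-2,6,6-trimethylcyclohex-2-en-1-one | CC1=C[C@@H](O)CC(C)(C)C1=O
F2 | step 4 | (4S)-4-[(tert-butyldimethylsilyl)oxy]-2,6,6-trimethylcyclohex-2-en-1-one | CC1=C[C@@H](O[Si](C)(C)C(C)(C)C)CC(C)(C)C1=O
F3 | step 4 | (E)-5-[(1R,4S)-4-[(tert-butyldimethylsilyl)oxy]-1-hydroxy-2,6,6-trimethylcyclohex-2-en-1-yl]-3-methylpent-2-en-4-yn-1-ol | CC1=C[C@@H](O[Si](C)(C)C(C)(C)C)CC(C)(C)[C@]1(O)C#C/C(C)=C/CO
F4 | step 4 | (2E,4E)-5-[(1R,4S)-4-[(tert-butyldimethylsilyl)oxy]-1-hydroxy-2,6,6-trimethylcyclohex-2-en-1-yl]-3-methylpenta-2,4-dien-1-ol | CC1=C[C@@H](O[Si](C)(C)C(C)(C)C)CC(C)(C)[C@]1(O)/C=C/C(C)=C/CO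
F5 | step 6 | (E)-5-[(1R,4S)-1-hydroxy-4-{[(2S)-2-methoxy-2-phenylacetyl]oxy}-2,6,6-trimethylcyclohex-2-en-1-yl]-3-methylpent-2-en-4-yn-1-yl acetate | CC1=C[C@@H](OC(=O)[C@@H](OC)c2ccccc2)CC(C)(C)[C@]1(O)C#C/C(C)=C/COC(C)=O
F6 | step 17 | (E)-5-[(4R)-4-hydroxy-2,6,6-trimethylcyclohex-1-en-1-yl]-3-methylpent-2-en-4-ynal | O=C/C=C(\C)C#CC1=C(C)C[C@@H](O)CC1(C)C
F7 | step 17 | (2E,4E,6E)-2,7-dimethylocta-2,4,6-triene-1,8-diol | OC/C(C)=C/C=C/C=C(\C)CO
F8 | step 17 | [(2E,4E,6E)-2,7-dimethylocta-2,4,6-triene-1,8-diyl]bis(triphenylphosphonium) dibromide | [Br-].[Br-].c1ccccc1[P+](c1ccccc1)(c1ccccc1)C/C(C)=C/C=C/C=C(\C)C[P+](c1ccccc1)(c1ccccc1)c1ccccc1
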